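All runs stem from a simulated flask for substances that don't exist; the scatter is artificial.

How much of Sunday's Sub is Prd at 96 min, and what are the two orders at Friday's charge?

| flask | Sub | Cat | time |
|---|---|---|---|
| Friday's | 0.300 M | 0.00150 M |  |
| Monday's | 0.150 M | 0.00150 M |  |
| Saturday's | 0.150 M | 0.00150 M |  |
| Wednesday's | 0.300 M | 0.00230 M |  |
| Sunday's | 0.120 M | 0.00150 M | 96 min |

- Friday's run (time / min: [Prd] / M): 19: 0.0464; 38: 0.0687; 58: 0.0803; 77: 0.0858; 96: 0.0869
- Monday's run (time / min: [Prd] / M): 19: 0.0642; 38: 0.0975; 58: 0.1178; 77: 0.1285; 96: 0.1351
- Saturday's run (time / min: [Prd] / M): 19: 0.0646; 38: 0.1004; 58: 0.1187; 77: 0.1299; 96: 0.1355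
- Wednesday's run (time / min: [Prd] / M): 19: 0.1178; 38: 0.1873; 58: 0.2250; 77: 0.2463; 96: 0.2576

(each reading ± 9 × 10⁻⁴ M)

* the exponent of [Cat] in the starting rate at the charge of the Friday's run (at the point where two percent of the Sub have become Prd)
* the exponent of [Sub] in the starting rate at the charge of the Friday's run (at the point where two percent of the Sub have become Prd) (one fixed amount of Prd, the same in the runs compared)
* Prd in the Sunday's run at 96 min, as a share of the Sub charged

- Overall: Sub -> Prd, with Cat as catalyst.
- Constant volume, constant temperature.
- Readings of a species count what is bound in complexes too.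
- An order is taken over about fifteen percent of the charge, up and down.

Sub is the limiting reagent, so I kept its books as fractions of the charge: each share is either turned to Prd or still unturned. Monday's flask at its first reading gave 0.0294 min⁻¹. This is the quantity I carried, the drain constant: the natural logarithm of the charge over the unturned Sub, divided by the time, a pseudo-first-order constant.

Monday, first reading: turned 42.8%, unturned 57.2%, constant 0.0294 min⁻¹

Monday, last reading: turned 90.1%, unturned 9.93%, constant 0.0241 min⁻¹

Friday, first reading: turned 15.5%, unturned 84.5%, constant 0.00884 min⁻¹

Across Monday's flask the whole-run constant fell to 82.0% of the first one, and across Friday's flask to 40.3% of its first one, so it is a drifting run average and not a true constant. As an estimate for Sunday's flask, I froze Monday's value from its last reading, taken at the asked time. Doubling the Sub from Monday's charge to Friday's lowered the first-reading constant, with exponent −1.73. I used that exponent to scale the constant to Sunday's charge, not as an order. For my order in Sub I compared the first readings of Friday's and Monday's flasks directly, which gave a chord over that doubling of −0.468, not the order at Friday's charge itself. Friday's and Wednesday's flasks hold the same Sub, so their first readings compare directly and give an order in Cat of 2.18.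

Sunday, constant: 0.0354 min⁻¹

Sunday, unturned: 3.34%

Sunday, turned: 96.7%

The forecast gave 2.2 for Cat, −0.8 for Sub and 93.5% for Sunday's flask, reasoning that “Sunday has less Sub than Monday, so more active catalyst”. My order in Sub was shallower, and my Sunday share was higher.

The simulation gave 2.2, −0.86 and, for Sunday's flask, 98.0%.

    Cat + Sub ⇌ Cat.Sub, settled at all times (5.180 L mol⁻¹)
    Cat.Sub + Cat → Prd + 2 Cat (9780 L mol⁻¹ min⁻¹)
    Cat.Sub → Z + Sub (0.04362 min⁻¹)
    Cat.Sub + Sub ⇌ Cat.Sub2, settled at all times (1.430 L mol⁻¹)

Sunday's flask left 2.00% unturned, a constant of 0.0408 min⁻¹, which is 1.39 times Monday's first-reading constant and above my frozen 0.0354 min⁻¹. Monday's constant puts a quarter turned at 9.79 min, and Saturday's flask took 9.59 min. Wednesday's first reading gives 11.0 min against 10.9 min. The order in Sub at Friday's charge is steep because Cat.Sub is parked with Sub as Cat.Sub2: the run without that parking gives −0.25 in place of −0.86.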